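**Plan**

1. Locants: C1 = OCH2 of the side chain, C3 = its carbinol carbon, C6 = ring CH bearing the chain, C7 = ring C(CH3)OH, C8 and C9 = ring CH2, C10 = ring CHOH, C11 = ring C(CH3)2.
2. Cuts, in retrosynthetic order: the aryl ether O–C1; the C10–H bond (back to the ketone); then C7–OH is removed and C7 re-joined to C9, which folds the cyclohexanone into a 5-methylbicyclo[3.1.0]hexan-2-one; then the cyclopropane CH2 (C8), the two C11 methyls, the ring bond C6–C11 and the bond C9–C10 are cut, leaving an enal derived from (R)-linalool.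
3. Forward: linalool chain (C1–C7, C9 and the C7 methyl) → enal → propargylic pivalate (C10 and C11 from trimethylsilylacetylene) → cyclopentenone (five-membered ring, C6–C11 bond) → gem-dimethylation → cyclopropane (C8) → hydrative opening to the six-membered ring → C10 reduction → coumarin ether.
4. Enabling feature: in ring C6–C11 the methyl carbinol C7 lies 1,4 to the oxygen-bearing C10. At the C10 ketone level the ring is a 4-hydroxy-4-methylcyclohexanone, the formal adduct of water to a cyclopropyl ketone, so it is the opened form of a cyclopentanone (C6, C7, C9, C10, C11) fused to a cyclopropane across C7–C9.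
5. Stereochemistry: C3 from (R)-linalool; C6 from a catalyst-set propargylic carbinol by chirality transfer in the cyclopentenone-forming step; C7 from cyclopropanation anti to the side chain followed by inversion on opening; C10 from equatorial hydride delivery.

Key step: step 10

Assumption: in step 7 the new C–C bond is taken to form on the alkene face anti to the departing pivalate, so the (3S)-pivalate leads to the (4S)-cyclopentenone; if the sense were opposite, the antipodal ProPhenol ligand would be used in step 4 and nothing else would change.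

**Route**

Step 1
Reactants: 1 (R)-(−)-linalool
Product: 2 (3R)-3,7-dimethyloct-6-ene-1,3-diol
Conditions: 9-BBN, THF, 0 °C to rt; then NaOH, H2O2 (aq), 0 °C
Reagents that add atoms: hydrogen peroxide, OO
Why: Brown hydroboration–oxidation, in which 9-BBN should add anti-Markovnikov to the monosubstituted vinyl group only and leave the trisubstituted alkene and the C3 stereocentre untouched.

Step 2
Reactants: 2 (3R)-3,7-dimethyloct-6-ene-1,3-diol
Product: 3 (4R)-2,2,4-trimethyl-4-(4-methylpent-3-en-1-yl)-1,3-dioxane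
Conditions: 2,2-dimethoxypropane, PPTS (cat.), CH2Cl2, rt
Reagents that add atoms: 2,2-dimethoxypropane, COC(C)(C)OC
Why: Acetal exchange (acetonide formation) should tie the primary and tertiary hydroxyls into a 1,3-dioxane that withstands the oxidations, bases and organometallic reagents ahead.

Step 3
Reactants: 3 (4R)-2,2,4-trimethyl-4-(4-methylpent-3-en-1-yl)-1,3-dioxane
Product: 5 (2E)-2-methyl-5-[(4R)-2,2,4-trimethyl-1,3-dioxan-4-yl]pent-2-enal, via allylic alcohol 4 (not isolated)
Conditions: SeO2 (cat.), t-BuOOH, CH2Cl2, rt; then MnO2, CH2Cl2, rt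
Reagents that add atoms: tert-butyl hydroperoxide, CC(C)(C)OO
Why: Selenium dioxide allylic oxidation (ene reaction then [2,3]-shift) should functionalise the (E)-methyl of the terminal trisubstituted alkene selectively, and MnO2 should carry the allylic alcohol on to the (E)-enal.

Step 4
Reactants: 5 (2E)-2-methyl-5-[(4R)-2,2,4-trimethyl-1,3-dioxan-4-yl]pent-2-enal; 6 trimethylsilylacetylene
Product: 7 (3R,4E)-4-methyl-7-[(4R)-2,2,4-trimethyl-1,3-dioxan-4-yl]-1-(trimethylsilyl)hept-4-en-1-yn-3-ol
Conditions: Me2Zn, ProPhenol ligand (cat.), Ph3PO (cat.), toluene, 0 °C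
Reagents that add atoms: none
Why: Catalytic enantioselective alkynylzinc addition to an α-branched enal, in which the dinuclear zinc–ProPhenol catalyst should set the carbinol centre (catalyst control; the ligand enantiomer is the one that gives the 3R adduct).

Step 5
Reactants: 7 (3R,4E)-4-methyl-7-[(4R)-2,2,4-trimethyl-1,3-dioxan-4-yl]-1-(trimethylsilyl)hept-4-en-1-yn-3-ol
Product: 8 (3S,4E)-4-methyl-7-[(4R)-2,2,4-trimethyl-1,3-dioxan-4-yl]hept-4-en-1-yn-3-ol
Conditions: K2CO3, MeOH, rt
Reagents that add atoms: none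
Why: Methoxide-mediated protodesilylation of the alkynylsilane should free the terminal alkyne without touching the carbinol (the descriptor changes only because the priorities change).

Step 6
Reactants: 8 (3S,4E)-4-methyl-7-[(4R)-2,2,4-trimethyl-1,3-dioxan-4-yl]hept-4-en-1-yn-3-ol
Product: 9 (3S,4E)-4-methyl-7-[(4R)-2,2,4-trimethyl-1,3-dioxan-4-yl]hept-4-en-1-yn-3-yl 2,2-dimethylpropanoate
Conditions: PivCl, pyridine, DMAP (cat.), CH2Cl2, 0 °C to rt
Reagents that add atoms: pivaloyl chloride, CC(C)(C)C(Cl)=O
Why: DMAP-catalysed acylation of the secondary propargylic alcohol should proceed with retention, since no bond to the stereocentre is broken.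

Step 7
Reactants: 9 (3S,4E)-4-methyl-7-[(4R)-2,2,4-trimethyl-1,3-dioxan-4-yl]hept-4-en-1-yn-3-yl 2,2-dimethylpropanoate
Product: 11 (4S)-3-methyl-4-{2-[(4R)-2,2,4-trimethyl-1,3-dioxan-4-yl]ethyl}cyclopent-2-en-1-one, via cyclopentadienyl pivalate 10 (not isolated)
Conditions: Ph3PAuCl (cat.), AgSbF6 (cat.), wet MeCN, −20 °C to rt
Reagents that add atoms: none
Why: Gold-catalysed Rautenstrauch rearrangement (1,2-acyloxy shift onto the activated alkyne, cyclisation of the vinylgold carbon onto the alkene, hydrolysis of the dienyl ester), in which the C6 centre should be set by chirality transfer from the propargylic carbon, the ring bond forming anti to the departing pivalate.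

Step 8
Reactants: 11 (4S)-3-methyl-4-{2-[(4R)-2,2,4-trimethyl-1,3-dioxan-4-yl]ethyl}cyclopent-2-en-1-one
Product: 13 (4R)-3,5,5-trimethyl-4-{2-[(4R)-2,2,4-trimethyl-1,3-dioxan-4-yl]ethyl}cyclopent-2-en-1-one, via monomethyl enone 12 (not isolated)
Conditions: LDA, THF, −78 °C, then MeI; repeated once in the same flask
Reagents that add atoms: iodomethane, CI
Why: Kinetic α′-enolate alkylation, twice, should build the quaternary C11 because LDA removes only the protons of the CH2 flanked by the carbonyl, and the second methyl erases the transient stereocentre (the C4 descriptor changes by priority only).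

Step 9
Reactants: 13 (4R)-3,5,5-trimethyl-4-{2-[(4R)-2,2,4-trimethyl-1,3-dioxan-4-yl]ethyl}cyclopent-2-en-1-one
Product: 14 (1R,4R,5R)-3,3,5-trimethyl-4-{2-[(4R)-2,2,4-trimethyl-1,3-dioxan-4-yl]ethyl}bicyclo[3.1.0]hexan-2-one
Conditions: Me3S(O)I, NaH, DMSO, rt to 50 °C
Reagents that add atoms: trimethylsulfoxonium iodide, C[S+](C)(C)=O.[I-]
Why: Corey–Chaykovsky cyclopropanation, in which dimethylsulfoxonium methylide should add to the enone at C7 anti to the neighbouring C6 side chain and the enolate then close the three-membered ring (3-exo-tet), so that the cyclopropane CH2 stands trans to the side chain at C7 and C9.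

Step 10
Reactants: 14 (1R,4R,5R)-3,3,5-trimethyl-4-{2-[(4R)-2,2,4-trimethyl-1,3-dioxan-4-yl]ethyl}bicyclo[3.1.0]hexan-2-one
Product: 16 (3S,4S)-3-[(3R)-3,5-dihydroxy-3-methylpentyl]-4-hydroxy-2,2,4-trimethylcyclohexan-1-one, via cyclopropyl ketone diol 15 (not isolated)
Conditions: HClO4 (1 M aq), THF, 0 °C to rt
Reagents that add atoms: water, O
Why: After fast hydrolysis of the acetonide, protonation of the ketone makes the C9–C7 ring-fusion bond the donor–acceptor bond of the cyclopropane; it should break towards the methyl-bearing tertiary C7 while water adds there and the C10 enol ketonises, turning the cyclopentanone into a 4-hydroxy-4-methylcyclohexanone. The closest known reaction type is the acid-catalysed homoconjugate (1,5-) addition to cyclopropyl ketones, as in the opening of 3,5-cyclosteroid 6-ketones and the acid-induced conversion of thujane ketones such as sabina ketone into p-menthanes. No ring is closed: the six-membered ring arises by cleavage of the zero-atom bridge of the bicyclo[3.1.0]hexane, a one-carbon expansion in which the ylide-derived CH2 becomes C8. The new C7 stereocentre is controlled by the cyclopropane placed anti to the side chain in step 9: water enters with inversion, opposite the breaking C7–C9 bond, and a freer cation would be attacked on the same face, anti to the axial C11 methyl, so the hydroxyl ends trans to the side chain. The step needs cleavage of the internal C9–C7 bond and not the C9–CH2 bond, and hydration and not elimination; the first is secured by the tertiary, methyl-substituted C7 against a primary terminus, the second by the water-rich medium at low temperature.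

Step 11
Reactants: 16 (3S,4S)-3-[(3R)-3,5-dihydroxy-3-methylpentyl]-4-hydroxy-2,2,4-trimethylcyclohexan-1-one
Product: 17 (1S,2S,4R)-2-[(3R)-3,5-dihydroxy-3-methylpentyl]-1,3,3-trimethylcyclohexane-1,4-diol
Conditions: LiB(s-Bu)3H (L-Selectride, excess), THF, −78 °C; then NaOH, H2O2
Reagents that add atoms: none
Why: Bulky trialkylborohydride reduction should attack the C10 ketone from the equatorial direction of the chair that keeps the side chain equatorial, giving the axial alcohol cis to the C7 hydroxyl, as in the reduction of 4,4-dimethyl-3-keto terpenoids to their 3α-alcohols; the free hydroxyls only consume hydride.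

Step 12
Reactants: 17 (1S,2S,4R)-2-[(3R)-3,5-dihydroxy-3-methylpentyl]-1,3,3-trimethylcyclohexane-1,4-diol; 18 umbelliferone (7-hydroxycoumarin)
Product: 19 7-{[(3R)-5-[(1S,2S,5R)-2,5-dihydroxy-2,6,6-trimethylcyclohexyl]-3-hydroxy-3-methylpentyl]oxy}-2H-chromen-2-one (CNP0210598.1)
Conditions: PPh3, DIAD, THF, 0 °C to rt
Reagents that add atoms: none
Why: Mitsunobu etherification, in which the acidic phenol should displace only the activated primary alcohol, the hindered axial secondary and the two tertiary hydroxyls being unreactive; no stereocentre is involved.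

**Compound list**

1 | (R)-(−)-linalool | CC(C)=CCC[C@@](C)(O)C=C | starting material
2 | (3R)-3,7-dimethyloct-6-ene-1,3-diol | CC(C)=CCC[C@@](C)(O)CCO | intermediate
3 | (4R)-2,2,4-trimethyl-4-(4-methylpent-3-en-1-yl)-1,3-dioxane | CC(C)=CCC[C@]1(C)CCOC(C)(C)O1 | intermediate
4 | (2E)-2-methyl-5-[(4R)-2,2,4-trimethyl-1,3-dioxan-4-yl]pent-2-en-1-ol (not isolated) | OC/C(C)=C/CC[C@]1(C)CCOC(C)(C)O1 | intermediate
5 | (2E)-2-methyl-5-[(4R)-2,2,4-trimethyl-1,3-dioxan-4-yl]pent-2-enal | O=C/C(C)=C/CC[C@]1(C)CCOC(C)(C)O1 | intermediate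
6 | trimethylsilylacetylene | C#C[Si](C)(C)C | starting material
7 | (3R,4E)-4-methyl-7-[(4R)-2,2,4-trimethyl-1,3-dioxan-4-yl]-1-(trimethylsilyl)hept-4-en-1-yn-3-ol | O[C@@H](C#C[Si](C)(C)C)/C(C)=C/CC[C@]1(C)CCOC(C)(C)O1 | intermediate
8 | (3S,4E)-4-methyl-7-[(4R)-2,2,4-trimethyl-1,3-dioxan-4-yl]hept-4-en-1-yn-3-ol | O[C@@H](C#C)/C(C)=C/CC[C@]1(C)CCOC(C)(C)O1 | intermediate
9 | (3S,4E)-4-methyl-7-[(4R)-2,2,4-trimethyl-1,3-dioxan-4-yl]hept-4-en-1-yn-3-yl 2,2-dimethylpropanoate | CC(C)(C)C(=O)O[C@@H](C#C)/C(C)=C/CC[C@]1(C)CCOC(C)(C)O1 | intermediate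
10 | (3S)-4-methyl-3-{2-[(4R)-2,2,4-trimethyl-1,3-dioxan-4-yl]ethyl}cyclopenta-1,4-dien-1-yl 2,2-dimethylpropanoate (not isolated) | CC(C)(C)C(=O)OC1=C[C@H](CC[C@]2(C)CCOC(C)(C)O2)C(C)=C1 | intermediate
11 | (4S)-3-methyl-4-{2-[(4R)-2,2,4-trimethyl-1,3-dioxan-4-yl]ethyl}cyclopent-2-en-1-one | O=C1C[C@H](CC[C@]2(C)CCOC(C)(C)O2)C(C)=C1 | intermediate
12 | 3,5-dimethyl-4-{2-[(4R)-2,2,4-trimethyl-1,3-dioxan-4-yl]ethyl}cyclopent-2-en-1-one, 5-methyl trans to the side chain (not isolated) | C[C@@H]1C(=O)C=C(C)[C@H]1CC[C@]2(C)CCOC(C)(C)O2 | intermediate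
13 | (4R)-3,5,5-trimethyl-4-{2-[(4R)-2,2,4-trimethyl-1,3-dioxan-4-yl]ethyl}cyclopent-2-en-1-one | CC1(C)C(=O)C=C(C)[C@H]1CC[C@]2(C)CCOC(C)(C)O2 | intermediate
14 | (1R,4R,5R)-3,3,5-trimethyl-4-{2-[(4R)-2,2,4-trimethyl-1,3-dioxan-4-yl]ethyl}bicyclo[3.1.0]hexan-2-one (side chain anti to the cyclopropane CH2) | CC1(C)C(=O)[C@@H]2C[C@]2(C)[C@H]1CC[C@]3(C)CCOC(C)(C)O3 | intermediate
15 | (1R,4R,5R)-4-[(3R)-3,5-dihydroxy-3-methylpentyl]-3,3,5-trimethylbicyclo[3.1.0]hexan-2-one (not isolated) | CC1(C)C(=O)[C@@H]2C[C@]2(C)[C@H]1CC[C@@](C)(O)CCO | intermediate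
16 | (3S,4S)-3-[(3R)-3,5-dihydroxy-3-methylpentyl]-4-hydroxy-2,2,4-trimethylcyclohexan-1-one | CC1(C)C(=O)CC[C@](C)(O)[C@H]1CC[C@@](C)(O)CCO | intermediate
17 | (1S,2S,4R)-2-[(3R)-3,5-dihydroxy-3-methylpentyl]-1,3,3-trimethylcyclohexane-1,4-diol | CC1(C)[C@H](O)CC[C@](C)(O)[C@H]1CC[C@@](C)(O)CCO | intermediate
18 | umbelliferone (7-hydroxy-2H-chromen-2-one) | Oc1ccc2ccc(=O)oc2c1 | starting material
19 | 7-{[(3R)-5-[(1S,2S,5R)-2,5-dihydroxy-2,6,6-trimethylcyclohexyl]-3-hydroxy-3-methylpentyl]oxy}-2H-chromen-2-one | CC1(C)[C@H](O)CC[C@](C)(O)[C@H]1CC[C@@](C)(O)CCOc1ccc2ccc(=O)oc2c1 | target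

Total step count: 12. Longest linear sequence: 12 steps (1 to 19).

**Steps most likely to fail**

Step 10. Proton loss from the developing C7 cation may outrun capture by water (elimination, then drift of the double bond into conjugation). The cyclopropane may also open at its CH2 carbon, and the acid may ionise the side-chain tertiary carbinol and erode C3. The fallback lowers the oxidation level so that far weaker acid suffices. It sets out from 14: NaBH4 in MeOH should give the cyclopropyl carbinol F1 (either epimer serves). A trace of HClO4 in acetone–water at 0 °C should then trigger the cyclopropylcarbinyl–homoallyl rearrangement, water again entering C7 anti to the breaking bond and the acetonide falling off, to give the homoallylic alcohol F2. VO(acac)2 with t-BuOOH should deliver the epoxide F3 cis to the C7 hydroxyl (homoallylic direction). LiAlH4 should open F3 at C9, the carbon remote from the quaternary C11, and the route is rejoined at 17.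

Step 9. Conjugate addition of the ylide to a β,β-disubstituted enone beside the branched C6 may be slow, and reversible γ-deprotonation by the ylide could erode the C6 configuration. The fallback installs the C7 oxygen and the extra ring carbon separately. It sets out from 13: Weitz–Scheffer epoxidation (H2O2, NaOH, MeOH) should give the epoxy ketone F4 with oxygen anti to the side chain. SmI2 in THF–MeOH at −78 °C should cleave the C–O bond α to the ketone and give the β-hydroxy ketone F5 with C7 intact. Me3SiCl and imidazole give the silyl ether F6. Me3SiCHN2 with BF3·OEt2 should insert one carbon on the CH2 side, the other α-carbon being quaternary (Tiffeneau–Demjanov-type diazoalkane homologation), giving the cyclohexanone F7 after protodesilylation on work-up. Aqueous HCl in THF then removes the silyl ether and the acetonide, and the route is rejoined at 16.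

Step 7. Ionisation to a free pentadienyl cation before ring closure would make chirality transfer to C6 incomplete, and the cationic gold may strip the acetonide. The fallback sets C6 by a sigmatropic chirality transfer and closes the ring by metathesis. It sets out from 5:
- MeMgBr gives the secondary alcohol F8 and MnO2 the methyl enone F9.
- Corey–Bakshi–Shibata reduction ((R)-methyl oxazaborolidine, BH3·SMe2) should give the (2S)-alcohol F10, and isobutyryl chloride with pyridine the ester F11.
- Ireland–Claisen rearrangement (LDA, Me3SiCl, THF, −78 °C to rt) should give the acid F12, with C6 set through a chair transition state and the C6–C11 bond and both C11 methyls already in place.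
- MeNHOMe·HCl with EDC gives the amide F13 and vinylmagnesium bromide the vinyl ketone F14.
- Ring-closing metathesis (second-generation Grubbs catalyst, CH2Cl2, 40 °C) should close the cyclopentenone with loss of propene, and the route is rejoined at 13.

Further compounds
F1 | step 10 | 3,3,5-trimethyl-4-{2-[(4R)-2,2,4-trimethyl-1,3-dioxan-4-yl]ethyl}bicyclo[3.1.0]hexan-2-ol (ring centres as in 14, carbinol epimers) | CC1(C)C(O)[C@@H]2C[C@]2(C)[C@H]1CC[C@]3(C)CCOC(C)(C)O3
F2 | step 10 | (1S,6S)-6-[(3R)-3,5-dihydroxy-3-methylpentyl]-1,5,5-trimethylcyclohex-3-en-1-ol | CC1(C)C=CC[C@](C)(O)[C@H]1CC[C@@](C)(O)CCO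
F3 | step 10 | 3,4-epoxide of F2, oxygen cis to the ring tertiary hydroxyl | CC1(C)[C@@H]2O[C@@H]2C[C@](C)(O)[C@H]1CC[C@@](C)(O)CCO
F4 | step 9 | 2,3-epoxide of 13, oxygen anti to the side chain | CC1(C)C(=O)[C@@H]2O[C@]2(C)[C@H]1CC[C@]3(C)CCOC(C)(C)O3
F5 | step 9 | (3S,4S)-4-hydroxy-2,2,4-trimethyl-3-{2-[(4R)-2,2,4-trimethyl-1,3-dioxan-4-yl]ethyl}cyclopentan-1-one | CC1(C)C(=O)C[C@](C)(O)[C@H]1CC[C@]2(C)CCOC(C)(C)O2
F6 | step 9 | trimethylsilyl ether of F5 | CC1(C)C(=O)C[C@](C)(O[Si](C)(C)C)[C@H]1CC[C@]2(C)CCOC(C)(C)O2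
F7 | step 9 | (3S,4S)-2,2,4-trimethyl-3-{2-[(4R)-2,2,4-trimethyl-1,3-dioxan-4-yl]ethyl}-4-(trimethylsilyloxy)cyclohexan-1-one | CC1(C)C(=O)CC[C@](C)(O[Si](C)(C)C)[C@H]1CC[C@]2(C)CCOC(C)(C)O2
F8 | step 7 | (3E)-3-methyl-6-[(4R)-2,2,4-trimethyl-1,3-dioxan-4-yl]hex-3-en-2-ol (carbinol epimers) | CC(O)/C(C)=C/CC[C@]1(C)CCOC(C)(C)O1
F9 | step 7 | (3E)-3-methyl-6-[(4R)-2,2,4-trimethyl-1,3-dioxan-4-yl]hex-3-en-2-one | CC(=O)/C(C)=C/CC[C@]1(C)CCOC(C)(C)O1
F10 | step 7 | (2S,3E)-3-methyl-6-[(4R)-2,2,4-trimethyl-1,3-dioxan-4-yl]hex-3-en-2-ol | C[C@H](O)/C(C)=C/CC[C@]1(C)CCOC(C)(C)O1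
F11 | step 7 | (2S,3E)-3-methyl-6-[(4R)-2,2,4-trimethyl-1,3-dioxan-4-yl]hex-3-en-2-yl 2-methylpropanoate | CC(C)C(=O)O[C@@H](C)/C(C)=C/CC[C@]1(C)CCOC(C)(C)O1
F12 | step 7 | (3R,4E)-2,2,4-trimethyl-3-{2-[(4R)-2,2,4-trimethyl-1,3-dioxan-4-yl]ethyl}hex-4-enoic acid | C/C=C(C)/[C@@H](CC[C@]1(C)CCOC(C)(C)O1)C(C)(C)C(=O)O
F13 | step 7 | (3R,4E)-N-methoxy-N,2,2,4-tetramethyl-3-{2-[(4R)-2,2,4-trimethyl-1,3-dioxan-4-yl]ethyl}hex-4-enamide | C/C=C(C)/[C@@H](CC[C@]1(C)CCOC(C)(C)O1)C(C)(C)C(=O)N(C)OC
F14 | step 7 | (5R,6E)-4,4,6-trimethyl-5-{2-[(4R)-2,2,4-trimethyl-1,3-dioxan-4-yl]ethyl}octa-1,6-dien-3-one | C/C=C(C)/[C@@H](CC[C@]1(C)CCOC(C)(C)O1)C(C)(C)C(=O)C=C
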